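The ester is disconnected between the acrylate carbonyl carbon and the (Z)-ethylidene-bearing α-carbon. The key step exploits the 1,3-relationship of that carbonyl carbon to the oxygen of the CH2O arm on the same α-carbon (O–CH2–C–C=O; the arene ring is a spectator). The carbonyl is parked on this oxygen as a mixed carbonate with the (S)-1-arylallyl alcohol, beside a (Z)-vinyl iodide. Iodine–lithium exchange then triggers a 1,3 O→C alkoxycarbonyl shift (an allylic analogue of the anionic Fries rearrangement). This forges the C–C bond with retention of olefin geometry and unveils the primary alkoxide, which is tigloylated in the same flask to give the target.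

Key step: step 6

Remark: commercial crotonaldehyde and tigloyl chloride are taken as their (E)-isomers. The L-(+)-tartrate Sharpless system is assumed to consume the (R)-enantiomer of a 1-arylallyl alcohol faster (the spatial sense known for 1-alkylallyl alcohols, with the descriptor changed because aryl outranks vinyl), so the (S)-alcohol is the one recovered.

Step 1
Reactants: 1 3,4,5-trimethoxybenzaldehyde; 2 vinylmagnesium bromide
Product: 3 rac-1-(3,4,5-trimethoxyphenyl)prop-2-en-1-ol
Conditions: THF, 0 °C; then aq. NH4Cl
Reagents that add atoms: none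
Why: Grignard 1,2-addition of the vinyl nucleophile to the aryl aldehyde should give the racemic secondary allylic alcohol; the stereocenter is formed without control and is resolved in step 2.

Step 2
Reactants: 3 rac-1-(3,4,5-trimethoxyphenyl)prop-2-en-1-ol
Product: 4 (S)-1-(3,4,5-trimethoxyphenyl)prop-2-en-1-ol
Conditions: Ti(OiPr)4 (cat.), L-(+)-DIPT (cat.), TBHP (0.6 equiv), 4 Å MS, CH2Cl2, −20 °C
Reagents that add atoms: none
Why: Sharpless kinetic resolution: the Ti/L-(+)-tartrate/TBHP system should epoxidise the (R)-enantiomer much faster, so the (S)-alcohol should be recovered in high enantiomeric purity past half conversion and separated from the epoxy alcohol by chromatography.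

Step 3
Reactants: 5 (E)-but-2-enal (crotonaldehyde)
Product: 6 (Z)-2-iodobut-2-enal
Conditions: I2, K2CO3, DMAP (cat.), THF/H2O 1:1, rt
Reagents that add atoms: iodine, II
Why: Nucleophile-catalysed α-iodination of an enal (conjugate addition of DMAP, iodination of the enolate, E1cB loss of DMAP) should give the thermodynamically preferred (Z)-2-iodoenal, in which methyl stays trans to the formyl group and is therefore cis to iodine.

Step 4
Reactants: 6 (Z)-2-iodobut-2-enal
Product: 7 (Z)-2-iodobut-2-en-1-ol
Conditions: NaBH4, THF/H2O 9:1, 0 °C
Reagents that add atoms: none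
Why: Borohydride 1,2-reduction of the aldehyde should leave the vinyl iodide and its geometry untouched.

Step 5
Reactants: 7 (Z)-2-iodobut-2-en-1-ol; 4 (S)-1-(3,4,5-trimethoxyphenyl)prop-2-en-1-ol
Product: 9 (Z)-2-iodobut-2-en-1-yl (S)-1-(3,4,5-trimethoxyphenyl)prop-2-en-1-yl carbonate, via (Z)-2-iodobut-2-enyl 4-nitrophenyl carbonate 8 (not isolated)
Conditions: 4-nitrophenyl chloroformate, pyridine, CH2Cl2, 0 °C; then 4, DMAP, i-Pr2NEt, CH2Cl2, 0 °C → rt
Reagents that add atoms: 4-nitrophenyl chloroformate, O=C(Cl)Oc1ccc(cc1)[N+](=O)[O-]
Why: Stepwise unsymmetrical carbonate synthesis (acyl substitution through an activated 4-nitrophenyl carbonate under DMAP catalysis); the primary alcohol is the one activated so that no ionisable acyl derivative of the 1-arylallyl alcohol is made, and only the O–H bond of 4 reacts, so its stereocenter is retained.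

Step 6
Reactants: 9 (Z)-2-iodobut-2-en-1-yl (S)-1-(3,4,5-trimethoxyphenyl)prop-2-en-1-yl carbonate; 10 (E)-2-methylbut-2-enoyl chloride (tigloyl chloride)
Product: 14 (S)-1-(3,4,5-trimethoxyphenyl)prop-2-en-1-yl (Z)-2-{[(E)-2-methylbut-2-enoyl]oxymethyl}but-2-enoate (target), via alkenyllithium 11 (not isolated), via lithium oxetanolate adduct 12 (not isolated), via lithium alkoxide 13 (not isolated)
Conditions: t-BuLi (2.0 equiv), THF/Et2O/pentane 4:1:1, −100 → −78 °C; then tigloyl chloride, −78 → 0 °C
Reagents that add atoms: none
Why: Proposed new method: iodine–lithium exchange, which should be faster than any carbonyl addition at −100 °C, gives the configurationally stable (Z)-alkenyllithium 11, whose sp2 carbanion adds to the tethered carbonate carbonyl; the strained tetrahedral adduct 12 collapses by ring opening to the acrylate ester and the primary lithium alkoxide 13, which tigloyl chloride then acylates. The closest known reaction types are the halogen–metal-exchange-triggered anionic Fries rearrangement of aryl esters, carbamates and carbonates (the same 1,3 O→C shift through a four-membered transition state) and the retro-[1,3]-Brook shift of 2-lithioallyl silyl ethers. The only ring closed is the transient oxetane of 12 (4-exo-trig), and no ring is formed in the product. No new stereocenter appears in the product, the C–O stereocenter is a spectator, and the Z geometry (ester carbonyl cis to methyl) follows from retention at the alkenyllithium carbon that carried iodine. The step needs the acyl shift to beat β-elimination of the allylic carbonate (to buta-1,2-diene) and deprotonation of the 1-arylallyl C–H; the very low temperature, lithium chelation to the carbonyl oxygen and the intramolecular trajectory are relied on for this. Both modes of collapse of 12 should converge, because a β-lactone formed by loss of the secondary alkoxide would be reopened by that alkoxide at the acyl carbon to the same 13.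

Compound list
1 | 3,4,5-trimethoxybenzaldehyde | COc1cc(C=O)cc(OC)c1OC | starting material
2 | vinylmagnesium bromide | C=C[Mg]Br | starting material
3 | rac-1-(3,4,5-trimethoxyphenyl)prop-2-en-1-ol | C=CC(O)c1cc(OC)c(OC)c(OC)c1 | intermediate
4 | (S)-1-(3,4,5-trimethoxyphenyl)prop-2-en-1-ol | C=C[C@H](O)c1cc(OC)c(OC)c(OC)c1 | intermediate
5 | (E)-but-2-enal (crotonaldehyde) | C/C=C/C=O | starting material
6 | (Z)-2-iodobut-2-enal | C/C=C(\I)C=O | intermediate
7 | (Z)-2-iodobut-2-en-1-ol | C/C=C(\I)CO | intermediate
8 | (Z)-2-iodobut-2-en-1-yl 4-nitrophenyl carbonate | C/C=C(\I)COC(=O)Oc1ccc(cc1)[N+](=O)[O-] | intermediate (not isolated)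
9 | (Z)-2-iodobut-2-en-1-yl (S)-1-(3,4,5-trimethoxyphenyl)prop-2-en-1-yl carbonate | C=C[C@H](OC(=O)OC/C(I)=C/C)c1cc(OC)c(OC)c(OC)c1 | intermediate
10 | (E)-2-methylbut-2-enoyl chloride (tigloyl chloride) | C/C=C(\C)C(=O)Cl | starting material
11 | (E)-2-lithiobut-2-en-1-yl (S)-1-(3,4,5-trimethoxyphenyl)prop-2-en-1-yl carbonate (alkenyllithium) | C=C[C@H](OC(=O)OC/C([Li])=C/C)c1cc(OC)c(OC)c(OC)c1 | intermediate (not isolated)
12 | lithium (Z)-3-ethylidene-2-{[(S)-1-(3,4,5-trimethoxyphenyl)prop-2-en-1-yl]oxy}oxetan-2-olate (tetrahedral adduct, either configuration at the ring carbon) | C=C[C@H](OC1(O[Li])OC/C1=C/C)c1cc(OC)c(OC)c(OC)c1 | intermediate (not isolated)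
13 | lithium alkoxide of (S)-1-(3,4,5-trimethoxyphenyl)prop-2-en-1-yl (Z)-2-(hydroxymethyl)but-2-enoate | C=C[C@H](OC(=O)/C(=C\C)CO[Li])c1cc(OC)c(OC)c(OC)c1 | intermediate (not isolated)
14 | (S)-1-(3,4,5-trimethoxyphenyl)prop-2-en-1-yl (Z)-2-{[(E)-2-methylbut-2-enoyl]oxymethyl}but-2-enoate | C=C[C@H](OC(=O)/C(=C\C)COC(=O)/C(C)=C/C)c1cc(OC)c(OC)c(OC)c1 | target

Total step count: 6
Longest linear sequence: 4 steps (5 → 6 → 7 → 9 → 14, or 1 → 3 → 4 → 9 → 14)

Steps most likely to fail

1. Step 6 (Proposed new method).
What may go wrong: β-elimination of the alkenyllithium toward the allylic carbonate oxygen may outrun the four-membered acyl shift. Intermolecular attack on a second carbonate may scramble which alkoxide is expelled. The alkenyllithium may instead be quenched by proton transfer from the acidic 1-arylallyl C–H.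
Fallback (known chemistry; sets out from 7 and 4, returns at 14): the oxygen is masked so that no good β-leaving group is present, and the same C–C bond is made intermolecularly. 7 is silylated (TBSCl, imidazole, DMF) to (Z)-tert-butyl[(2-iodobut-2-en-1-yl)oxy]dimethylsilane F1. 4 is treated with carbonyldiimidazole (CH2Cl2, 0 °C) to give (S)-1-(3,4,5-trimethoxyphenyl)prop-2-en-1-yl 1H-imidazole-1-carboxylate F2, used crude. F1 is lithiated (t-BuLi, Et2O, −78 °C) and the alkenyllithium is added to F2 in THF at −78 °C; this C-alkoxycarbonylation of an organolithium by an alkoxycarbonyl imidazole should give (S)-1-(3,4,5-trimethoxyphenyl)prop-2-en-1-yl (Z)-2-{[(tert-butyldimethylsilyl)oxy]methyl}but-2-enoate F3. HF·pyridine (THF, 0 °C) should free (S)-1-(3,4,5-trimethoxyphenyl)prop-2-en-1-yl (Z)-2-(hydroxymethyl)but-2-enoate F4. Acylation of F4 with 10 (pyridine, DMAP, CH2Cl2, 0 °C) returns to 14.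

2. Step 2.
What may go wrong: slow epoxidation of the monosubstituted alkene may erode the rate difference, so that high enantiomeric purity is reached only at high conversion. Titanium-promoted ionisation of the electron-rich benzylic allylic alcohol may cause racemisation or 1,3-transposition.
Fallback (sets out from 1 and 2, returns at 4): the stereocenter is set by catalytic asymmetric addition instead of resolution. 2 is transmetalated with ZnCl2 (0.5 equiv, Et2O) to divinylzinc F5. F5 is added to 1 in toluene at 0 °C with catalytic (2S)-(−)-3-exo-morpholinoisoborneol, an amino alcohol that directs organozinc addition to the Si face of aryl aldehydes, and should give 4 directly.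

3. Step 5.
What may go wrong: slow acyl transfer to the hindered secondary alcohol may allow carbonate exchange to symmetrical carbonates. Acid-assisted ionisation of the 1-arylallyl C–O bond may occur during the long reaction time.
Fallback (sets out from 7, returns at 9): the carbonate is closed by O-alkylation instead of acyl substitution. 7 is converted with PBr3 (Et2O, 0 °C) to (Z)-1-bromo-2-iodobut-2-ene F6. 4 is stirred with Cs2CO3 and Bu4NI in DMF under CO2 (1 atm), and the resulting alkyl carbonate anion is alkylated by F6 at rt (three-component carbonate synthesis) to give 9.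

Further compounds
F1 | step 6 | (Z)-tert-butyl[(2-iodobut-2-en-1-yl)oxy]dimethylsilane | C/C=C(\I)CO[Si](C)(C)C(C)(C)C
F2 | step 6 | (S)-1-(3,4,5-trimethoxyphenyl)prop-2-en-1-yl 1H-imidazole-1-carboxylate | C=C[C@H](OC(=O)n1ccnc1)c1cc(OC)c(OC)c(OC)c1
F3 | step 6 | (S)-1-(3,4,5-trimethoxyphenyl)prop-2-en-1-yl (Z)-2-{[(tert-butyldimethylsilyl)oxy]methyl}but-2-enoate | C=C[C@H](OC(=O)/C(=C\C)CO[Si](C)(C)C(C)(C)C)c1cc(OC)c(OC)c(OC)c1
F4 | step 6 | (S)-1-(3,4,5-trimethoxyphenyl)prop-2-en-1-yl (Z)-2-(hydroxymethyl)but-2-enoate | C=C[C@H](OC(=O)/C(=C\C)CO)c1cc(OC)c(OC)c(OC)c1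
F5 | step 2 | divinylzinc | C=C[Zn]C=C
F6 | step 5 | (Z)-1-bromo-2-iodobut-2-ene | C/C=C(\I)CBr
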